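**Retrosynthetic overview**
1. The last C–C bond is the CH2–CH= bond next to the butenolide. A nickel-catalysed decarboxylative alkenylation joins a (Z)-alkenyl bromide carrying ring A to the N-hydroxyphthalimide ester of a butenolide-acetic acid, and one desilylation follows.
2. Ring B (butenolide) is released from a cis-fused bis-lactone (ring B plus sacrificial ring C) by retro-oxa-Michael opening. Rings B and C close together, with the lactone C=O taken from CO, in a palladium-catalysed oxidative carbonylative bis-lactonisation of an acyclic (S)-3-hydroxypent-4-enoic acid made by an acetate aldol.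
3. The left half is joined by B-alkyl Suzuki coupling of a ring A dienol with an iodo/bromo diene. The Z-alkene comes from anti-carbomagnesiation of propargyl alcohol and the E-alkene from alkyne hydrozirconation.
4. Ring A comes from a Michael–Claisen annulation of two acyclic pieces, a Stork–Danheiser vinylation and a CBS reduction.
5. Ring order: ring A in step 1, rings B and C in one operation in step 13, ring C opened again in step 14.

Atom labels used below: ring A = C1 (CMe2), C2, C3, C4 (CHOH), C5 (CMe), C6. The chain is C7–C15, with Me on C9 and CH2OH on C13. Ring B = O, C16 (OCH), C17 (C–CH2OH), C18 (=CH), C19 (C=O).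

**Step 1**
Reactants: 1 2-methylpentan-3-one; 2 methyl acrylate
Product: 4 2,4,4-trimethylcyclohexane-1,3-dione, via methyl 4,4-dimethyl-5-oxoheptanoate 3 (not isolated)
Conditions: KOtBu (1.1 equiv), THF, 0 °C → rt; then 2 M HCl
Reagents that add atoms: none
Why: Michael–Claisen (Dieckmann-type) annulation in which the Michael additions are reversible and only the adduct formed through the isopropyl carbon can close to a 1,3-dione that keeps an acidic C–H between its carbonyls, so its stable enolate drains the equilibrium and ring A is closed without any lasting stereocentre.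

**Step 2**
Reactants: 4 2,4,4-trimethylcyclohexane-1,3-dione
Product: 5 3-isobutoxy-2,6,6-trimethylcyclohex-2-en-1-one
Conditions: i-BuOH, p-TsOH (5 mol %), toluene, Dean–Stark reflux
Reagents that add atoms: 2-methylpropan-1-ol CC(C)CO
Why: Acid-catalysed vinylogous esterification with azeotropic removal of water, in which the alcohol adds to the carbonyl remote from the gem-dimethyl group, so the enol ether oxygen sits on the future C4 and the hindered carbonyl (future C6) stays free.

**Step 3**
Reactants: 5 3-isobutoxy-2,6,6-trimethylcyclohex-2-en-1-one; 6 vinylmagnesium bromide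
Product: 8 2,4,4-trimethyl-3-vinylcyclohex-2-en-1-one, via tertiary carbinol 7 (not isolated)
Conditions: THF, 0 °C → rt; then 1 M HCl, rt
Reagents that add atoms: none
Why: Stork–Danheiser sequence in which 1,2-addition to the vinylogous ester carbonyl and acid-induced loss of isobutanol transpose the enone, which puts the vinyl group on C6 next to the gem-dimethyl carbon and the carbonyl on C4.

**Step 4**
Reactants: 8 2,4,4-trimethyl-3-vinylcyclohex-2-en-1-one
Product: 9 (1S)-2,4,4-trimethyl-3-vinylcyclohex-2-en-1-ol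
Conditions: (R)-Me-CBS oxazaborolidine (15 mol %), catecholborane (1.8 equiv), toluene, −78 °C; aqueous work-up
Reagents that add atoms: none
Why: Corey–Bakshi–Shibata reduction in which the alkenyl flank (C5) is the large and the CH2 flank (C3) the small substituent, so the (R)-catalyst delivers hydride to the face that gives the (S)-carbinol at C4, and catecholborane at low temperature leaves the diene untouched.

**Step 5**
Reactants: 10 pent-3-yn-1-ol
Product: 11 5-bromopent-2-yne
Conditions: CBr4, PPh3, CH2Cl2, 0 °C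
Reagents that add atoms: carbon tetrabromide BrC(Br)(Br)Br
Why: Appel reaction, an SN2 displacement of the oxyphosphonium group by bromide at a primary carbon that leaves the internal alkyne alone.

**Step 6**
Reactants: 11 5-bromopent-2-yne; 12 propargyl alcohol
Product: 15 (2Z)-3-bromo-2-(pent-3-yn-1-yl)prop-2-en-1-ol, via pent-3-yn-1-ylmagnesium bromide 13 (not isolated), via oxamagnesacycle 14 (not isolated)
Conditions: Mg, THF, 40 °C; then 12 (0.4 equiv), CuI (10 mol %), THF/Et2O, 0 °C → rt; then NBS, −30 → 0 °C; aqueous work-up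
Reagents that add atoms: N-bromosuccinimide O=C1CCC(=O)N1Br
Why: Copper-catalysed alkoxide-directed anti-carbomagnesiation of propargyl alcohol (Duboudin-type), in which the alkyl group goes to the inner alkyne carbon (C13) and magnesium to the terminal carbon (C14) cis to CH2O in a five-membered chelate, and NBS brominates the C–Mg bond with retention, which fixes the Z geometry of C13=C14.

**Step 7**
Reactants: 15 (2Z)-3-bromo-2-(pent-3-yn-1-yl)prop-2-en-1-ol
Product: 17 (5E)-2-[(Z)-bromomethylidene]-6-iodohept-5-en-1-ol, via alkenylzirconocene chloride 16 (not isolated)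
Conditions: Cp2Zr(H)Cl (2.5 equiv), THF, rt → 40 °C; then I2, 0 °C; aqueous work-up
Reagents that add atoms: iodine II
Why: Schwartz hydrozirconation–iodinolysis, in which syn addition of Zr–H (zirconium settling on the methyl-bearing carbon C9 after equilibration by excess reagent) and iodinolysis with retention give the E iodide, while the trisubstituted bromoalkene is too hindered to react.

**Step 8**
Reactants: 9 (1S)-2,4,4-trimethyl-3-vinylcyclohex-2-en-1-ol; 17 (5E)-2-[(Z)-bromomethylidene]-6-iodohept-5-en-1-ol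
Product: 19 (1S)-3-[(3E,7Z)-8-bromo-7-(hydroxymethyl)-3-methylocta-3,7-dien-1-yl]-2,4,4-trimethylcyclohex-2-en-1-ol, via B-alkyl-9-BBN borinate 18 (not isolated)
Conditions: 9-BBN (2.2 equiv), THF, rt; then 17, Pd(dppf)Cl2 (5 mol %), AsPh3 (10 mol %), Cs2CO3, DMF/H2O, rt
Reagents that add atoms: none
Why: Hydroboration and B-alkyl Suzuki–Miyaura coupling, in which 9-BBN adds only to the terminal vinyl carbon (C8) of the diene and zerovalent palladium at room temperature inserts into C–I far faster than into C–Br, so C8–C9 forms with retention of the E geometry while the Z bromide and C4 stay untouched.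

**Step 9**
Reactants: 20 2-methylenepropane-1,3-diol
Product: 21 2-{[(tert-butyldiphenylsilyl)oxy]methyl}prop-2-en-1-ol
Conditions: NaH (1.0 equiv), THF, rt; then TBDPSCl (1.0 equiv)
Reagents that add atoms: tert-butyl(chloro)diphenylsilane CC(C)(C)[Si](Cl)(c1ccccc1)c1ccccc1
Why: O-silylation of the monosodium alkoxide, which forms as a sparingly soluble salt from one equivalent of NaH and so desymmetrises the diol in favour of the monoether.

**Step 10**
Reactants: 21 2-{[(tert-butyldiphenylsilyl)oxy]methyl}prop-2-en-1-ol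
Product: 22 2-{[(tert-butyldiphenylsilyl)oxy]methyl}prop-2-enal
Conditions: MnO2 (excess), CH2Cl2, rt
Reagents that add atoms: none
Why: MnO2 allylic oxidation, which is selective for the allylic alcohol, stops at the aldehyde and is neutral enough for the silyl ether and the reactive enal.

**Step 11**
Reactants: 22 2-{[(tert-butyldiphenylsilyl)oxy]methyl}prop-2-enal; 23 (S)-2-hydroxy-1,2,2-triphenylethyl acetate ((S)-HYTRA)
Product: 24 (1S)-2-hydroxy-1,2,2-triphenylethyl (3S)-3-hydroxy-4-{[(tert-butyldiphenylsilyl)oxy]methyl}pent-4-enoate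
Conditions: LDA (2.2 equiv), THF, −78 → 0 °C; then 22, −78 °C or below; aqueous work-up; recrystallisation
Reagents that add atoms: none
Why: Braun acetate aldol addition, in which the doubly lithiated (S)-HYTRA enolate adds 1,2 to the enal from the face that gives the (S)-carbinol at C16 (the same sense as its additions to α-branched aldehydes) and crystallisation removes the minor diastereomer.

**Step 12**
Reactants: 24 (1S)-2-hydroxy-1,2,2-triphenylethyl (3S)-3-hydroxy-4-{[(tert-butyldiphenylsilyl)oxy]methyl}pent-4-enoate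
Product: 25 (3S)-3-hydroxy-4-{[(tert-butyldiphenylsilyl)oxy]methyl}pent-4-enoic acid
Conditions: LiOH, THF/MeOH/H2O, rt; then 1 M HCl to pH 3
Reagents that add atoms: lithium hydroxide [Li+].[OH-]
Why: Ester saponification that touches no bond at C16, frees the carboxylic acid needed as the first nucleophile of step 13 and returns the auxiliary diol.

**Step 13 (key step)**
Reactants: 25 (3S)-3-hydroxy-4-{[(tert-butyldiphenylsilyl)oxy]methyl}pent-4-enoic acid
Product: 26 (3aR,6aS)-3a-{[(tert-butyldiphenylsilyl)oxy]methyl}tetrahydrofuro[3,2-b]furan-2,5-dione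
Conditions: PdCl2 (10 mol %), CuCl2 (3 equiv), NaOAc (3 equiv), AcOH, CO (1 atm), rt
Reagents that add atoms: carbon monoxide [C-]#[O+]
Why: Oxidative carbonylative bis-lactonisation (Semmelhack-type oxycarbonylation with divalent palladium), in which the carboxylate attacks the palladium-bound 1,1-disubstituted alkene at C17 (5-exo), the resulting alkylpalladium at C18 has no β-hydrogen and inserts CO (C19), and the C16 hydroxyl captures the acylpalladium, so rings C and B close in one operation, only the cis-fused bicycle can form (C17 follows from C16) and the C16–O bond is never broken.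

**Step 14**
Reactants: 26 (3aR,6aS)-3a-{[(tert-butyldiphenylsilyl)oxy]methyl}tetrahydrofuro[3,2-b]furan-2,5-dione; 27 N-hydroxyphthalimide
Product: 29 1,3-dioxoisoindolin-2-yl [(2S)-3-{[(tert-butyldiphenylsilyl)oxy]methyl}-5-oxo-2,5-dihydrofuran-2-yl]acetate, via butenolide-acetic acid 28 (not isolated)
Conditions: Et3N (1.05 equiv), CH2Cl2, 0 °C → rt, 1 h; then 27 (2.2 equiv), DIC (1.1 equiv), 0 °C → rt
Reagents that add atoms: none
Why: Retro-oxa-Michael (E1cB) opening followed by carbodiimide esterification, in which loss of the tertiary C17 carboxylate gives the more substituted conjugated butenolide, the alternative opening is reversible through re-addition of its carboxylate to an unsubstituted β-carbon and so funnels to 28, the C16–O bond is kept, and excess N-hydroxyphthalimide holds the amine protonated so that the active ester does not eliminate.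

**Step 15**
Reactants: 19 (1S)-3-[(3E,7Z)-8-bromo-7-(hydroxymethyl)-3-methylocta-3,7-dien-1-yl]-2,4,4-trimethylcyclohex-2-en-1-ol; 29 1,3-dioxoisoindolin-2-yl [(2S)-3-{[(tert-butyldiphenylsilyl)oxy]methyl}-5-oxo-2,5-dihydrofuran-2-yl]acetate
Product: 30 (5S)-4-{[(tert-butyldiphenylsilyl)oxy]methyl}-5-[(2Z,6E)-3-(hydroxymethyl)-9-[(3S)-3-hydroxy-2,6,6-trimethylcyclohex-1-en-1-yl]-7-methylnona-2,6-dien-1-yl]furan-2(5H)-one
Conditions: NiBr2(diglyme) (10 mol %), 4,4'-di-tert-butyl-2,2'-bipyridine (12 mol %), Zn (2.5 equiv), 29 (1.5 equiv), DMA, rt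
Reagents that add atoms: none
Why: Nickel-catalysed reductive decarboxylative alkenylation (cross-electrophile coupling of an N-hydroxyphthalimide ester with an alkenyl bromide), in which zerovalent nickel inserts into C14–Br with retention, single-electron reduction of the ester releases CO2 and the primary C15 radical, and reductive elimination forms C14–C15 under neutral conditions that spare the free hydroxyls, the butenolide and both stereocentres (the radical sits next to C16, not on it).

**Step 16**
Reactants: 30 (5S)-4-{[(tert-butyldiphenylsilyl)oxy]methyl}-5-[(2Z,6E)-3-(hydroxymethyl)-9-[(3S)-3-hydroxy-2,6,6-trimethylcyclohex-1-en-1-yl]-7-methylnona-2,6-dien-1-yl]furan-2(5H)-one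
Product: 31 (5S)-4-(hydroxymethyl)-5-[(2Z,6E)-3-(hydroxymethyl)-9-[(3S)-3-hydroxy-2,6,6-trimethylcyclohex-1-en-1-yl]-7-methylnona-2,6-dien-1-yl]furan-2(5H)-one
Conditions: HF·pyridine, pyridine/THF, 0 °C → rt
Reagents that add atoms: none
Why: Fluoride-driven desilylation under buffered, non-basic conditions, which avoids deprotonation at C16 and ionisation of the allylic C4 alcohol.

**Compound list**
1 | 2-methylpentan-3-one | CCC(=O)C(C)C | starting material
2 | methyl acrylate | C=CC(=O)OC | starting material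
3 | methyl 4,4-dimethyl-5-oxoheptanoate | CCC(=O)C(C)(C)CCC(=O)OC | intermediate
4 | 2,4,4-trimethylcyclohexane-1,3-dione | CC1C(=O)CCC(C)(C)C1=O | intermediate
5 | 3-isobutoxy-2,6,6-trimethylcyclohex-2-en-1-one | CC(C)COC1=C(C)C(=O)C(C)(C)CC1 | intermediate
6 | vinylmagnesium bromide | C=C[Mg]Br | starting material
7 | 3-isobutoxy-2,6,6-trimethyl-1-vinylcyclohex-2-en-1-ol (racemic tertiary carbinol) | C=CC1(O)C(C)=C(OCC(C)C)CCC1(C)C | intermediate
8 | 2,4,4-trimethyl-3-vinylcyclohex-2-en-1-one | C=CC1=C(C)C(=O)CCC1(C)C | intermediate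
9 | (1S)-2,4,4-trimethyl-3-vinylcyclohex-2-en-1-ol | C=CC1=C(C)[C@@H](O)CCC1(C)C | intermediate
10 | pent-3-yn-1-ol | CC#CCCO | starting material
11 | 5-bromopent-2-yne | CC#CCCBr | intermediate
12 | propargyl alcohol | C#CCO | starting material
13 | pent-3-yn-1-ylmagnesium bromide | CC#CCC[Mg]Br | intermediate
14 | 4-(pent-3-yn-1-yl)-2,5-dihydro-1,2-oxamagnesole (chelated alkenylmagnesium alkoxide) | CC#CCCC1=C[Mg]OC1 | intermediate
15 | (2Z)-3-bromo-2-(pent-3-yn-1-yl)prop-2-en-1-ol | CC#CCC/C(CO)=C/Br | intermediate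
16 | (E)-alkenylzirconocene chloride from 15, with the hydroxyl bound as a zirconocene chloride alkoxide | Cl[Zr](C1C=CC=C1)(C1C=CC=C1)/C(C)=C/CC/C(CO[Zr](Cl)(C1C=CC=C1)C1C=CC=C1)=C/Br | intermediate
17 | (5E)-2-[(Z)-bromomethylidene]-6-iodohept-5-en-1-ol | I/C(C)=C/CC/C(CO)=C/Br | intermediate
18 | B-alkyl-9-BBN from 9, with the C4 oxygen bound as a 9-BBN borinate | CC1=C(CCB2C3CCCC2CCC3)C(C)(C)CC[C@@H]1OB1C2CCCC1CCC2 | intermediate
19 | (1S)-3-[(3E,7Z)-8-bromo-7-(hydroxymethyl)-3-methylocta-3,7-dien-1-yl]-2,4,4-trimethylcyclohex-2-en-1-ol | CC1=C(CC/C(C)=C/CC/C(CO)=C/Br)C(C)(C)CC[C@@H]1O | intermediate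
20 | 2-methylenepropane-1,3-diol | C=C(CO)CO | starting material
21 | 2-{[(tert-butyldiphenylsilyl)oxy]methyl}prop-2-en-1-ol | C=C(CO)CO[Si](c1ccccc1)(c1ccccc1)C(C)(C)C | intermediate
22 | 2-{[(tert-butyldiphenylsilyl)oxy]methyl}prop-2-enal | C=C(C=O)CO[Si](c1ccccc1)(c1ccccc1)C(C)(C)C | intermediate
23 | (S)-2-hydroxy-1,2,2-triphenylethyl acetate ((S)-HYTRA) | CC(=O)O[C@@H](c1ccccc1)C(O)(c1ccccc1)c1ccccc1 | starting material
24 | (1S)-2-hydroxy-1,2,2-triphenylethyl (3S)-3-hydroxy-4-{[(tert-butyldiphenylsilyl)oxy]methyl}pent-4-enoate | C=C(CO[Si](c1ccccc1)(c1ccccc1)C(C)(C)C)[C@@H](O)CC(=O)O[C@@H](c1ccccc1)C(O)(c1ccccc1)c1ccccc1 | intermediate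
25 | (3S)-3-hydroxy-4-{[(tert-butyldiphenylsilyl)oxy]methyl}pent-4-enoic acid | C=C(CO[Si](c1ccccc1)(c1ccccc1)C(C)(C)C)[C@@H](O)CC(=O)O | intermediate
26 | (3aR,6aS)-3a-{[(tert-butyldiphenylsilyl)oxy]methyl}tetrahydrofuro[3,2-b]furan-2,5-dione (cis-fused bis-lactone, rings B and C) | O=C1C[C@]2(CO[Si](c3ccccc3)(c3ccccc3)C(C)(C)C)OC(=O)C[C@@H]2O1 | intermediate
27 | N-hydroxyphthalimide | O=C1c2ccccc2C(=O)N1O | starting material
28 | [(2S)-3-{[(tert-butyldiphenylsilyl)oxy]methyl}-5-oxo-2,5-dihydrofuran-2-yl]acetic acid | OC(=O)C[C@@H]1OC(=O)C=C1CO[Si](c1ccccc1)(c1ccccc1)C(C)(C)C | intermediate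
29 | 1,3-dioxoisoindolin-2-yl [(2S)-3-{[(tert-butyldiphenylsilyl)oxy]methyl}-5-oxo-2,5-dihydrofuran-2-yl]acetate | O=C(C[C@@H]1OC(=O)C=C1CO[Si](c1ccccc1)(c1ccccc1)C(C)(C)C)ON1C(=O)c2ccccc2C1=O | intermediate
30 | TBDPS ether of the target at the ring B hydroxymethyl group (full name in step 15) | CC1=C(CC/C(C)=C/CC/C(=C/C[C@@H]2OC(=O)C=C2CO[Si](c2ccccc2)(c2ccccc2)C(C)(C)C)CO)C(C)(C)CC[C@@H]1O | intermediate
31 | (5S)-4-(hydroxymethyl)-5-[(2Z,6E)-3-(hydroxymethyl)-9-[(3S)-3-hydroxy-2,6,6-trimethylcyclohex-1-en-1-yl]-7-methylnona-2,6-dien-1-yl]furan-2(5H)-one (CNP0330392.1) | CC1=C(CC/C(C)=C/CC/C(=C/C[C@@H]2OC(=O)C=C2CO)CO)C(C)(C)CC[C@@H]1O | target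

**Total step count:** 16.
**Longest linear sequence:** 8 steps (steps 9–16). The ring A line (steps 1–4, 8, 15, 16) has 7 steps and the chain line (steps 5–8, 15, 16) has 6.

**Three steps most likely to fail**

**Step 13.** The carboxylate may be too weak a first nucleophile, or the quaternary C17–O bond may not form.
- The fallback sets out from 24 and comes back at 26.
- The ester is reduced with LiBH4 (THF/MeOH) to (3S)-4-{[(tert-butyldiphenylsilyl)oxy]methyl}pent-4-ene-1,3-diol F1.
- The carbonylation is then run in its classical ene-diol mode (PdCl2, CuCl2, NaOAc, AcOH, CO), where a primary hydroxyl opens the cascade. This gives (3aR,6aS)-3a-{[(tert-butyldiphenylsilyl)oxy]methyl}hexahydrofuro[3,2-b]furan-2-one F2.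
- The ring CH2–O of its tetrahydrofuran is oxidised to the lactone carbonyl with RuCl3/NaIO4, which gives 26.

**Step 14.** The bis-lactone may open in the wrong direction, or C16 may erode under base.
- The fallback sets out from 25 and comes back at 28. It builds ring B alone and without base-induced elimination.
- The acid is masked with 4-methoxybenzyl chloride/K2CO3 (DMF) as 4-methoxybenzyl (3S)-3-hydroxy-4-{[(tert-butyldiphenylsilyl)oxy]methyl}pent-4-enoate F3.
- The C16 hydroxyl is acylated with acryloyl chloride/i-Pr2NEt to 4-methoxybenzyl (3S)-3-(acryloyloxy)-4-{[(tert-butyldiphenylsilyl)oxy]methyl}pent-4-enoate F4.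
- Ring-closing metathesis (second-generation Grubbs catalyst, CH2Cl2, reflux) gives 4-methoxybenzyl [(2S)-3-{[(tert-butyldiphenylsilyl)oxy]methyl}-5-oxo-2,5-dihydrofuran-2-yl]acetate F5.
- TFA/CH2Cl2 at 0 °C frees acid 28, which enters the esterification half of step 14.

**Step 15.** The reductive coupling may suffer from homocoupling, β-acyloxy elimination at nickel or slow alkenyl bromide activation.
- The fallback sets out from 19 and comes back at 31. It replaces the two-electrophile coupling by a preformed alkenyl nucleophile.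
- Both hydroxyls are silylated (TBSCl, imidazole, DMF) to the bis-TBS ether of bromide 19 F6.
- Br/Li exchange (t-BuLi, −78 °C) and ZnCl2 give the (Z)-alkenylzinc chloride F7.
- Decarboxylative Negishi-type alkenylation of 29 with Ni(acac)2/2,2'-bipyridine (THF/DMF, rt) gives the tris-silyl ether of the target F8.
- Global desilylation with HF·pyridine gives 31.

**Further compounds**
F1 | step 13 | (3S)-4-{[(tert-butyldiphenylsilyl)oxy]methyl}pent-4-ene-1,3-diol | C=C(CO[Si](c1ccccc1)(c1ccccc1)C(C)(C)C)[C@@H](O)CCO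
F2 | step 13 | (3aR,6aS)-3a-{[(tert-butyldiphenylsilyl)oxy]methyl}hexahydrofuro[3,2-b]furan-2-one | O=C1C[C@]2(CO[Si](c3ccccc3)(c3ccccc3)C(C)(C)C)OCC[C@@H]2O1
F3 | step 14 | 4-methoxybenzyl (3S)-3-hydroxy-4-{[(tert-butyldiphenylsilyl)oxy]methyl}pent-4-enoate | C=C(CO[Si](c1ccccc1)(c1ccccc1)C(C)(C)C)[C@@H](O)CC(=O)OCc1ccc(OC)cc1
F4 | step 14 | 4-methoxybenzyl (3S)-3-(acryloyloxy)-4-{[(tert-butyldiphenylsilyl)oxy]methyl}pent-4-enoate | C=C(CO[Si](c1ccccc1)(c1ccccc1)C(C)(C)C)[C@@H](OC(=O)C=C)CC(=O)OCc1ccc(OC)cc1
F5 | step 14 | 4-methoxybenzyl [(2S)-3-{[(tert-butyldiphenylsilyl)oxy]methyl}-5-oxo-2,5-dihydrofuran-2-yl]acetate | COc1ccc(COC(=O)C[C@@H]2OC(=O)C=C2CO[Si](c2ccccc2)(c2ccccc2)C(C)(C)C)cc1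
F6 | step 15 | bis-TBS ether of bromide 19 | CC1=C(CC/C(C)=C/CC/C(CO[Si](C)(C)C(C)(C)C)=C/Br)C(C)(C)CC[C@@H]1O[Si](C)(C)C(C)(C)C
F7 | step 15 | (Z)-alkenylzinc chloride from F6 | CC1=C(CC/C(C)=C/CC/C(CO[Si](C)(C)C(C)(C)C)=C/[Zn]Cl)C(C)(C)CC[C@@H]1O[Si](C)(C)C(C)(C)C
F8 | step 15 | tris-silyl ether of the target (two TBS, one TBDPS) | CC1=C(CC/C(C)=C/CC/C(=C/C[C@@H]2OC(=O)C=C2CO[Si](c2ccccc2)(c2ccccc2)C(C)(C)C)CO[Si](C)(C)C(C)(C)C)C(C)(C)CC[C@@H]1O[Si](C)(C)C(C)(C)C
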